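**Plan**

- Ring labels: A is the methoxy ring, B the para-phenylene, C the phenol ring (C1 bridge, C4 hydroxyl, C5 oxygen to ring D) and D the meta-phenylene. The retrosynthesis first puts a bromine on C3 of ring C, then cuts the C5(ring C)–O(ring D) ether, then the two CH2–CH2 bridges (as Wittig C=C bonds) and the ring A–O–ring B ether (SNAr).
- Enabling feature: the ring D oxygen sits on C5 of ring C, next to the free C4 hydroxyl. This ortho-aryloxyphenol is what a phenol oxidative coupling leaves behind, so a 3,5-dibromo-4-hydroxyphenyl ring C is oxidised at the anode and trapped by the ring D phenol.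
- Forward: rings D and A are joined by a Wittig reaction, ring B is added by SNAr and ring C by a second Wittig reaction. One hydrogenation saturates both bridges and frees the ring C phenol. Dibromination, MOM removal, anodic closure of the only new ring (19-membered) and hydrodebromination follow.
- Stereochemistry: the target has no stereocentre, and the alkene geometry of the Wittig products is erased by hydrogenation.

Key step: step 10

Remark on the chemistry: 3-hydroxy-4-methoxybenzyl alcohol (the reduced form of isovanillin) and 4-(benzyloxy)benzyl chloride are taken as purchased. The Wittig products are expected as E/Z mixtures and are carried on as such, so their SMILES carry no alkene descriptors.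

**Route**

Step 1
Reactants: 1 3-hydroxybenzaldehyde
Product: 2 3-(methoxymethoxy)benzaldehyde
Conditions: MOMCl, iPr2NEt, CH2Cl2, 0 °C to rt
Reagents that add atoms: chloromethyl methyl ether, COCCl
Why: O-alkylation of the phenol (MOM ether formation) masks the ring D hydroxyl as an acetal that should survive ylide bases, hot carbonate, hydrogenation and NBS and leave later with dilute acid.

Step 2
Reactants: 3 3-hydroxy-4-methoxybenzyl alcohol
Product: 4 (3-hydroxy-4-methoxybenzyl)triphenylphosphonium bromide
Conditions: PPh3·HBr, MeCN, reflux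
Reagents that add atoms: triphenylphosphine hydrobromide, Br.c1ccc(cc1)P(c1ccccc1)c1ccccc1
Why: Direct phosphonium salt formation from a benzylic alcohol, in which the para-methoxy group stabilises the benzylic cation that PPh3 captures and the free phenol is tolerated.

Step 3
Reactants: 4 (3-hydroxy-4-methoxybenzyl)triphenylphosphonium bromide; 2 3-(methoxymethoxy)benzaldehyde
Product: 6 2-methoxy-5-{2-[3-(methoxymethoxy)phenyl]ethenyl}phenol (E/Z mixture), via phenoxide ylide 5 (not isolated)
Conditions: KOtBu (2.2 equiv), THF, 0 °C; then 2, rt; AcOH quench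
Reagents that add atoms: none
Why: Wittig olefination in which the first equivalent of base takes the phenol proton and the second forms the semi-stabilised ylide; the phenoxide is meta to the ylide carbon and so should not interfere.

Step 4
Reactants: 6 2-methoxy-5-{2-[3-(methoxymethoxy)phenyl]ethenyl}phenol (E/Z mixture); 7 4-fluorobenzaldehyde
Product: 8 4-(2-methoxy-5-{2-[3-(methoxymethoxy)phenyl]ethenyl}phenoxy)benzaldehyde (E/Z mixture)
Conditions: K2CO3, DMF, 120 °C
Reagents that add atoms: none
Why: SNAr displacement of fluoride activated by the para-formyl group, by the only free phenoxide in the molecule, forms the ring A–O–ring B ether.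

Step 5
Reactants: 9 4-(benzyloxy)benzyl chloride
Product: 10 [4-(benzyloxy)benzyl]triphenylphosphonium chloride
Conditions: PPh3, toluene, reflux
Reagents that add atoms: triphenylphosphine, c1ccc(cc1)P(c1ccccc1)c1ccccc1
Why: SN2 quaternisation of PPh3 by a reactive benzylic chloride, with the salt expected to crystallise from the hot solvent.

Step 6
Reactants: 10 [4-(benzyloxy)benzyl]triphenylphosphonium chloride; 8 4-(2-methoxy-5-{2-[3-(methoxymethoxy)phenyl]ethenyl}phenoxy)benzaldehyde (E/Z mixture)
Product: 12 1-(benzyloxy)-4-{2-[4-(2-methoxy-5-{2-[3-(methoxymethoxy)phenyl]ethenyl}phenoxy)phenyl]ethenyl}benzene (E/Z mixture at both C=C), via benzylidene phosphorane 11 (not isolated)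
Conditions: KOtBu (1.1 equiv), THF, 0 °C; then 8, rt
Reagents that add atoms: none
Why: Wittig olefination of a non-enolisable aryl aldehyde with a benzylic ylide attaches ring C and completes the open-chain four-ring carbon skeleton.

Step 7
Reactants: 12 1-(benzyloxy)-4-{2-[4-(2-methoxy-5-{2-[3-(methoxymethoxy)phenyl]ethenyl}phenoxy)phenyl]ethenyl}benzene (E/Z mixture at both C=C)
Product: 13 4-{2-[4-(2-methoxy-5-{2-[3-(methoxymethoxy)phenyl]ethyl}phenoxy)phenyl]ethyl}phenol
Conditions: H2 (1 atm), 10% Pd/C, EtOAc–THF, rt
Reagents that add atoms: none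
Why: Heterogeneous catalytic hydrogenation saturates both stilbene double bonds and hydrogenolyses the benzyl ether in one operation, while the MOM acetal and the diaryl ether are inert under neutral conditions.

Step 8
Reactants: 13 4-{2-[4-(2-methoxy-5-{2-[3-(methoxymethoxy)phenyl]ethyl}phenoxy)phenyl]ethyl}phenol
Product: 14 2,6-dibromo-4-{2-[4-(2-methoxy-5-{2-[3-(methoxymethoxy)phenyl]ethyl}phenoxy)phenyl]ethyl}phenol
Conditions: NBS (2.05 equiv), iPr2NH (0.1 equiv), CH2Cl2, 0 °C
Reagents that add atoms: N-bromosuccinimide, O=C1CCC(=O)N1Br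
Why: Amine-catalysed electrophilic ortho-bromination of a phenol by NBS, in which the para-blocked free phenol of ring C should take both bromines much faster than the MOM-masked ring D or the alkoxy-substituted ring A.

Step 9
Reactants: 14 2,6-dibromo-4-{2-[4-(2-methoxy-5-{2-[3-(methoxymethoxy)phenyl]ethyl}phenoxy)phenyl]ethyl}phenol
Product: 15 2,6-dibromo-4-[2-(4-{5-[2-(3-hydroxyphenyl)ethyl]-2-methoxyphenoxy}phenyl)ethyl]phenol
Conditions: conc. HCl (cat.), MeOH–THF, 50 °C
Reagents that add atoms: none
Why: Acid-catalysed acetal cleavage (MOM removal by transacetalisation to methanol) frees the ring D phenol without affecting the methyl ether, the diaryl ether or the C–Br bonds.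

Step 10
Reactants: 15 2,6-dibromo-4-[2-(4-{5-[2-(3-hydroxyphenyl)ethyl]-2-methoxyphenoxy}phenyl)ethyl]phenol
Product: 17 monobromo macrocycle (the target skeleton carrying Br on ring C at C3 ortho to the C4 hydroxyl), via macrocyclic bromo dienone 16 (not isolated)
Conditions: constant-current electrolysis (about 2.1 F/mol), glassy-carbon anode, Pt cathode, undivided cell, LiClO4, LiOMe (0.2 equiv), MeOH, about 1 mM, rt; then Zn dust, AcOH, rt
Reagents that add atoms: none
Why: Substoichiometric methoxide, renewed at the cathode, ionises only the acidic 2,6-dibromophenol of ring C, and this phenolate is oxidised at low potential by two electrons to a phenoxonium ion while the neutral ring D phenol and the ether-bearing rings A and B stay below their oxidation potentials. The tethered ring D hydroxyl adds to a bromine-bearing ortho carbon to give the 6-aryloxy-6-bromocyclohexa-2,4-dienone 16, which zinc in acetic acid reduces with loss of bromide and rearomatisation to the 2-aryloxy-6-bromophenol 17. The closest known reaction type is the anodic or Tl(NO3)3-mediated oxidation of ortho,ortho'-dihalophenols to diaryl ethers followed by zinc reduction, which has closed isodityrosine-type macrocycles. The 19-membered ring closes by intramolecular capture of the ring C cation by an oxygen nucleophile at high dilution, and no stereocentre remains because the quaternary carbon of 16 is lost on rearomatisation. The step needs oxidation of ring C alone and attack through oxygen at an ortho carbon: selective ionisation secures the first, the bridge blocks the para carbon (a para methanol adduct would be returned to 15 by the zinc), the two ortho carbons are equivalent, and the bromines steer towards C–O rather than C–C coupling and supply the leaving group.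

Step 11
Reactants: 17 monobromo macrocycle (the target skeleton carrying Br on ring C at C3 ortho to the C4 hydroxyl)
Product: 18 CNP0132125.0
Conditions: H2 (1 atm), 10% Pd/C, Et3N, EtOAc–MeOH, rt
Reagents that add atoms: none
Why: Palladium-catalysed hydrogenolysis of the aryl C–Br bond (hydrodehalogenation) with Et3N as acid scavenger removes the bromine, and nothing else in the molecule is reducible under these conditions.

**Compound list**

1 | 3-hydroxybenzaldehyde | O=Cc1cccc(O)c1 | starting material
2 | 3-(methoxymethoxy)benzaldehyde | COCOc1cccc(C=O)c1 | intermediate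
3 | 3-hydroxy-4-methoxybenzyl alcohol | COc1ccc(CO)cc1O | starting material
4 | (3-hydroxy-4-methoxybenzyl)triphenylphosphonium bromide | COc1ccc(C[P+](c2ccccc2)(c2ccccc2)c2ccccc2)cc1O.[Br-] | intermediate
5 | potassium 2-methoxy-5-[(triphenylphosphoranylidene)methyl]phenolate (phenoxide ylide) | COc1ccc(C=P(c2ccccc2)(c2ccccc2)c2ccccc2)cc1[O-].[K+] | intermediate (not isolated)
6 | 2-methoxy-5-{2-[3-(methoxymethoxy)phenyl]ethenyl}phenol, E/Z mixture | COCOc1cccc(C=Cc2ccc(OC)c(O)c2)c1 | intermediate
7 | 4-fluorobenzaldehyde | O=Cc1ccc(F)cc1 | starting material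
8 | 4-(2-methoxy-5-{2-[3-(methoxymethoxy)phenyl]ethenyl}phenoxy)benzaldehyde, E/Z mixture | COCOc1cccc(C=Cc2ccc(OC)c(Oc3ccc(C=O)cc3)c2)c1 | intermediate
9 | 4-(benzyloxy)benzyl chloride | ClCc1ccc(OCc2ccccc2)cc1 | starting material
10 | [4-(benzyloxy)benzyl]triphenylphosphonium chloride | [Cl-].c1ccc(COc2ccc(C[P+](c3ccccc3)(c3ccccc3)c3ccccc3)cc2)cc1 | intermediate
11 | [4-(benzyloxy)benzylidene]triphenylphosphorane | c1ccc(COc2ccc(C=P(c3ccccc3)(c3ccccc3)c3ccccc3)cc2)cc1 | intermediate (not isolated)
12 | 1-(benzyloxy)-4-{2-[4-(2-methoxy-5-{2-[3-(methoxymethoxy)phenyl]ethenyl}phenoxy)phenyl]ethenyl}benzene, E/Z mixture at both double bonds | COCOc1cccc(C=Cc2ccc(OC)c(Oc3ccc(C=Cc4ccc(OCc5ccccc5)cc4)cc3)c2)c1 | intermediate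
13 | 4-{2-[4-(2-methoxy-5-{2-[3-(methoxymethoxy)phenyl]ethyl}phenoxy)phenyl]ethyl}phenol | COCOc1cccc(CCc2ccc(OC)c(Oc3ccc(CCc4ccc(O)cc4)cc3)c2)c1 | intermediate
14 | 2,6-dibromo-4-{2-[4-(2-methoxy-5-{2-[3-(methoxymethoxy)phenyl]ethyl}phenoxy)phenyl]ethyl}phenol | COCOc1cccc(CCc2ccc(OC)c(Oc3ccc(CCc4cc(Br)c(O)c(Br)c4)cc3)c2)c1 | intermediate
15 | 2,6-dibromo-4-[2-(4-{5-[2-(3-hydroxyphenyl)ethyl]-2-methoxyphenoxy}phenyl)ethyl]phenol (open-chain bis(bibenzyl), dibromophenol ring C, free ring D phenol) | COc1ccc(CCc2cccc(O)c2)cc1Oc1ccc(CCc2cc(Br)c(O)c(Br)c2)cc1 | intermediate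
16 | macrocyclic 2,6-dibromo-6-aryloxycyclohexa-2,4-dienone: ring C as dienone, its sp3 carbon next to the carbonyl carrying Br and the ring D oxygen, racemic at that carbon | COc1ccc2cc1Oc1ccc(cc1)CCC1=CC(Br)(Oc3cccc(c3)CC2)C(=O)C(Br)=C1 | intermediate (not isolated)
17 | monobromo macrocycle: target skeleton with Br on ring C at C3, ortho to the C4 hydroxyl | COc1ccc2cc1Oc1ccc(cc1)CCc1cc(Br)c(O)c(c1)Oc1cccc(c1)CC2 | intermediate
18 | CNP0132125.0: 19-membered bis(bibenzyl) macrocycle with methoxy ring A, para-phenylene ring B, phenol ring C and meta-phenylene ring D | COc1ccc2cc1Oc1ccc(cc1)CCc1ccc(O)c(c1)Oc1cccc(c1)CC2 | target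

**Count and risks**

Total step count: 11. Longest linear sequence: 9 steps (steps 2, 3, 4, 6, 7, 8, 9, 10, 11 from 3; equally steps 1, 3, 4, 6, 7, 8, 9, 10, 11 from 1).

Steps most likely to fail:

1. Step 10. The ring C cation may be captured by methanol at an ortho carbon or by a second molecule (oligomerisation) faster than by the distant, un-ionised ring D hydroxyl, and some oxidation of ring D could lead to C–C coupling. The fallback closes the same C5(ring C)–O bond by copper-mediated Ullmann etherification and sets out from 14. Benzylation of the dibromophenol (BnBr, K2CO3, DMF) should give 2-(benzyloxy)-1,3-dibromo-5-{2-[4-(2-methoxy-5-{2-[3-(methoxymethoxy)phenyl]ethyl}phenoxy)phenyl]ethyl}benzene F1. Acidic MOM removal (HCl, MeOH–THF) should give the ring D phenol 3-{2-[3-(4-{2-[4-(benzyloxy)-3,5-dibromophenyl]ethyl}phenoxy)-4-methoxyphenyl]ethyl}phenol F2. Intramolecular Ullmann coupling at either of the two equivalent C–Br bonds (CuCl, 2,2,6,6-tetramethylheptane-3,5-dione, Cs2CO3, NMP, 120 °C, high dilution) should give the O-benzyl monobromo macrocycle F3. Hydrogenolysis (H2, Pd/C, NaOAc, EtOAc–MeOH) removes the benzyl group and the remaining bromine together and comes back to the route at 18.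

2. Step 8. Bromination may spill over onto the alkoxy-activated rings A and D, or stop after the first bromine. The fallback brings the bromines in with ring C and reduces the bridges with diimide instead of by catalytic hydrogenation; it sets out from 8. Commercial 3,5-dibromo-4-hydroxybenzaldehyde is reduced (NaBH4, MeOH) to 3,5-dibromo-4-hydroxybenzyl alcohol F4 and converted (PPh3·HBr, MeCN, reflux) into (3,5-dibromo-4-hydroxybenzyl)triphenylphosphonium bromide F5. A Wittig reaction of F5 with 8 (KOtBu, 2.2 equiv, THF) should give 2,6-dibromo-4-{2-[4-(2-methoxy-5-{2-[3-(methoxymethoxy)phenyl]ethenyl}phenoxy)phenyl]ethenyl}phenol F6. Diimide (TsNHNH2, NaOAc, THF–H2O, reflux) saturates both double bonds without touching the C–Br bonds and comes back to the route at 14.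

3. Step 3. The doubly deprotonated phosphonium salt may be poorly soluble and slow to react, so the olefination may stall or the aldehyde may be consumed by side reactions. The fallback masks the phenol first and sets out from 4. Silylation (TBSCl, imidazole, DMF) should give {3-[(tert-butyldimethylsilyl)oxy]-4-methoxybenzyl}triphenylphosphonium bromide F7. A Wittig reaction with 2 (KOtBu, 1.05 equiv, THF) should give tert-butyl(2-methoxy-5-{2-[3-(methoxymethoxy)phenyl]ethenyl}phenoxy)dimethylsilane F8. Desilylation (Bu4NF, THF) comes back to the route at 6.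

**Further compounds**

F1 | step 10 | 2-(benzyloxy)-1,3-dibromo-5-{2-[4-(2-methoxy-5-{2-[3-(methoxymethoxy)phenyl]ethyl}phenoxy)phenyl]ethyl}benzene | COCOc1cccc(CCc2ccc(OC)c(Oc3ccc(CCc4cc(Br)c(OCc5ccccc5)c(Br)c4)cc3)c2)c1
F2 | step 10 | 3-{2-[3-(4-{2-[4-(benzyloxy)-3,5-dibromophenyl]ethyl}phenoxy)-4-methoxyphenyl]ethyl}phenol | COc1ccc(CCc2cccc(O)c2)cc1Oc1ccc(CCc2cc(Br)c(OCc3ccccc3)c(Br)c2)cc1
F3 | step 10 | O-benzyl monobromo macrocycle (17 with the ring C hydroxyl as benzyl ether) | COc1ccc2cc1Oc1ccc(cc1)CCc1cc(Br)c(OCc3ccccc3)c(c1)Oc1cccc(c1)CC2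
F4 | step 8 | 3,5-dibromo-4-hydroxybenzyl alcohol | OCc1cc(Br)c(O)c(Br)c1
F5 | step 8 | (3,5-dibromo-4-hydroxybenzyl)triphenylphosphonium bromide | Oc1c(Br)cc(C[P+](c2ccccc2)(c2ccccc2)c2ccccc2)cc1Br.[Br-]
F6 | step 8 | 2,6-dibromo-4-{2-[4-(2-methoxy-5-{2-[3-(methoxymethoxy)phenyl]ethenyl}phenoxy)phenyl]ethenyl}phenol, E/Z mixture at both double bonds | COCOc1cccc(C=Cc2ccc(OC)c(Oc3ccc(C=Cc4cc(Br)c(O)c(Br)c4)cc3)c2)c1
F7 | step 3 | {3-[(tert-butyldimethylsilyl)oxy]-4-methoxybenzyl}triphenylphosphonium bromide | COc1ccc(C[P+](c2ccccc2)(c2ccccc2)c2ccccc2)cc1O[Si](C)(C)C(C)(C)C.[Br-]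
F8 | step 3 | tert-butyl(2-methoxy-5-{2-[3-(methoxymethoxy)phenyl]ethenyl}phenoxy)dimethylsilane, E/Z mixture | COCOc1cccc(C=Cc2ccc(OC)c(O[Si](C)(C)C(C)(C)C)c2)c1
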